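(The earlier runs and the new flask were generated by integration with constants of no real substance, and the scatter is random.)

Count the ligand first.

| setting | north | north-west | alder | larch |
|---|---|---|---|---|
| starting complex | 0.025 M | 0.038 M | 0.050 M | 0.050 M |
| incoming ligand | 0.10 M | 0.10 M | 0.100 M | 0.100 M |
| temperature | 25 °C | 36 °C |  |  |
| remark | run made earlier | run made earlier | at 20 °C throughout | at 20 °C until 10 h, from then on at 40 °C |
| time |  |  | 50 h | 30 h |

- north (time / h: complex with two exchanged / %, starting complex / %): 4.00: 3.8, 87.1; 8.00: 5.4, 75.3; 12.0: 11.8, 66.4; 15.0: 17.7, 58.7; 20.0: 24.6, 51.3; 25.0: 34.3, 42.7; 30.0: 40.4, 39.4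
- north-west (time / h: complex with two exchanged / %, starting complex / %): 1.00: 2.6, 90.4; 2.00: 5.1, 79.8; 2.50: 4.9, 73.1; 4.00: 11.6, 63.7; 5.00: 16.4, 58.6; 10.0: 36.2, 37.8; 15.0: 53.1, 24.6

(readings scatter by 1 percentage point)

- a reading or a percentage of complex with two exchanged counts all its forms, free or not

* the winner by amount of complex with two exchanged, in percent of the starting complex charged; "neither" if no more than 2 percentage points parts them (alder / larch / neither)
* how much complex with two exchanged is there at the end, in percent of the starting complex charged: alder
* how much complex with two exchanged is there at the end, in percent of the starting complex charged: larch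

The readings give a rate for the first exchange, taken as first order in starting complex and in incoming ligand. The ligand used at a reading follows from the balance: one per starting complex lost, and a second per complex with two exchanged. Dividing the negative logarithm of the fraction of starting complex left by the time and the mean ligand, then scaling to 0.100 M, gives 0.0384 h⁻¹ at 25 °C (north, 25.0 h) and 0.124 h⁻¹ at 36 °C (north-west, 15.0 h). Both are readings with their scatter. A constant factor per degree carries them to 0.0226 h⁻¹ at 20 °C and 0.189 h⁻¹ at 40 °C.

The inverses form a ladder of pseudo-first-order lifetimes. The shortest is 5.29 h at 40 °C, and the hot stage of larch lasts 3.78 such lifetimes. The cold start of larch covers a quarter of the 44.2 h lifetime at 20 °C, and alder stays on that rung for 50 h. Larch collects 4.01 and alder 1.13 of ligand dose, the hours at each temperature divided by that lifetime and summed.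

Both flasks charge two equivalents. If each lost starting complex took both ligands at once, the rate would go with [starting complex] squared, and the fraction left would be the reciprocal of one plus the dose: 47.0% in alder, 20.0% in larch. The gap of 20.2% in the last north reading has taken one ligand, so these fractions lean high. North readings with 51.3% and 42.7% left showed 24.6% and 34.3% of product, which brackets alder. North-west showed 53.1% with 24.6% left, so larch should stand higher.

The forecast, resting on “Alder and larch are exactly stoichiometric”, names larch: alder 33% (27% to 39%), larch 69% (60% to 76%).

The flasks give 33.6% for alder and 67.2% for larch.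

    starting complex + incoming ligand → leaving ligand + complex with one exchanged (k = 0.00352 L mol⁻¹ min⁻¹, Ea = 84.0 kJ mol⁻¹)
    complex with one exchanged + incoming ligand → leaving ligand + complex with two exchanged (k = 0.00862 L mol⁻¹ min⁻¹, Ea = 66.0 kJ mol⁻¹)
    crystals ⇌ complex with two exchanged, rate k3*(cs3 - [complex with two exchanged]) while solid is left; crystals form when [complex with two exchanged] > cs3 (solubility = 22.0 mM, k = 0.0424 min⁻¹)
    (constants at 20 °C)

In larch at 12.3 h, the first exchange uses ligand 1.4 times as fast as the second. Starting complex ends at 15% against the dose's 20.0%, and at 45% against 47.0% in alder. A neighbour of larch charges 0.17 M of incoming ligand. With E the excess over two equivalents and L the charge, the fraction left is E/(L·exp(dose·E/L) − (L − E)), and the dose of 6.82 gives 2.58%. That flask leaves 2.0%, with 94.6% of complex with two exchanged.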